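**Retrosynthetic overview**

1. The C6 tiglate goes on last, by Mitsunobu inversion of the 6R carbinol 18 with tiglic acid 19.
2. Key step: the ten-membered carbocycle is closed at C6–C7 by an intramolecular chromium-mediated (Nozaki–Hiyama–Kishi) allylation of a Z-dienal by a ring-locked α-(bromomethyl)butenolide (16 → 18). This single step makes the macrocycle, C6, C7 and the exocyclic methylene; it replaces the more usual plan of an open-chain Barbier lactone synthesis followed by a separate RCM or NHK macrocyclisation.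
3. The butenolide allyl donor comes from RCM of a 2-(bromomethyl)acrylate on a C8 vinyl carbinol; the furanone comes from acetylide opening of hydroxy lactone 6 by a Z-enyne and gold-catalysed 5-endo cyclisation.
4. C10 is bought with (S)-citramalic acid; C8 is set by a catalytic asymmetric vinylation; C7 and C6 are set in the ring closure.
5. Ring order: furanone (step 6), then butenolide (step 8), then carbocycle (step 11).

Numbering used below (germacrane): C1 ketone, C2=C3 furanone enol ether, C4(Me)=C5, C6 acyloxy carbinol, C7, C8 lactone carbinol, C9H2, C10 quaternary carbon, C11=C13H2, C12 lactone carbonyl.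

Assumption 1: 7 is bought as the pure Z isomer.
Assumption 2: the chromium-mediated ring closure follows the usual closed chair of a geometry-locked allylchromium and so gives the anti (6R) carbinol; the tiglate is therefore introduced with inversion.

**Route**

Step 1
Reactants: 1 (S)-citramalic acid
Product: 2 2-[(4S)-2,2,4-trimethyl-5-oxo-1,3-dioxolan-4-yl]acetic acid
Conditions: 2,2-dimethoxypropane, p-TsOH·H2O (cat.), acetone, rt
Reagents that add atoms: 2,2-dimethoxypropane, COC(C)(C)OC
Why: Acid-catalysed acetalisation (dioxolanone formation) engages only the α-hydroxy acid pair in a five-membered ring, so the C10 stereocentre bought with 1 is kept while its tertiary hydroxyl and adjacent carboxyl are masked and the distal carboxyl stays free.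

Step 2
Reactants: 2 2-[(4S)-2,2,4-trimethyl-5-oxo-1,3-dioxolan-4-yl]acetic acid
Product: 4 2-[(4S)-2,2,4-trimethyl-5-oxo-1,3-dioxolan-4-yl]acetaldehyde, via acid chloride 3 (not isolated)
Conditions: (COCl)2, DMF (cat.), CH2Cl2, 0 °C to rt, evaporate; then H2 (1 atm), Pd/BaSO4 (5 mol%), 2,6-lutidine, THF, rt
Reagents that add atoms: none
Why: Rosenmund reduction of the acid chloride made in the same flask stops at the aldehyde because the amine-buffered Pd/BaSO4 catalyst reduces neither aldehydes nor the dioxolanone, and the quaternary C10 cannot epimerise.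

Step 3
Reactants: 4 2-[(4S)-2,2,4-trimethyl-5-oxo-1,3-dioxolan-4-yl]acetaldehyde
Product: 6 (3S,5S)-5-ethenyl-3-hydroxy-3-methyloxolan-2-one, via hydroxy dioxolanone 5 (not isolated)
Conditions: (CH2=CH)2Zn (1.5 equiv), (+)-MIB [(2R)-3-exo-morpholinoisoborneol, 10 mol%], toluene, −20 to 0 °C; aq. NH4Cl; then p-TsOH (cat.), CH2Cl2, rt
Reagents that add atoms: divinylzinc, C=C[Zn]C=C
Why: Amino-alcohol-catalysed asymmetric vinylzinc addition delivers vinyl to the Re face of the aldehyde under ligand control and sets C8 as S (the ligand is the antipode of the one that gives (S)-1-phenylpropan-1-ol from PhCHO and Et2Zn), after which the new hydroxyl transacylates onto the dioxolanone carbonyl under acid with loss of acetone to give the lactone, whose minor C8 epimer is a separable diastereomer.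

Step 4
Reactants: 7 (2Z)-3-methylpent-2-en-4-yn-1-ol
Product: 8 tert-butyldimethyl{[(2Z)-3-methylpent-2-en-4-yn-1-yl]oxy}silane
Conditions: TBSCl, imidazole, CH2Cl2, 0 °C to rt
Reagents that add atoms: tert-butyldimethylsilyl chloride (TBSCl), CC(C)(C)[Si](C)(C)Cl
Why: Routine silyl ether formation, needed because a free cis-disposed primary hydroxyl would later add 5-exo to the activated ynone and aromatise to a furan.

Step 5
Reactants: 8 tert-butyldimethyl{[(2Z)-3-methylpent-2-en-4-yn-1-yl]oxy}silane; 6 (3S,5S)-5-ethenyl-3-hydroxy-3-methyloxolan-2-one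
Product: 10 (2Z,7S,9S)-1-[(tert-butyldimethylsilyl)oxy]-7,9-dihydroxy-3,7-dimethylundeca-2,10-dien-4-yn-6-one, via lithium acetylide 9 (not isolated)
Conditions: 8 (2.4 equiv), n-BuLi (2.3 equiv), THF, −78 °C; then 6 (1.0 equiv), −78 to −40 °C; aq. NH4Cl
Reagents that add atoms: none
Why: Acetylide addition to a lactone (acyl substitution arrested at the lithium hemiketal) forms the C1–C2 bond, the first equivalent of 9 only deprotonating the tertiary hydroxyl (returning 8) and the second adding to the carbonyl, while C10 has no α-hydrogen to enolise and both stereocentres are untouched.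

Step 6
Reactants: 10 (2Z,7S,9S)-1-[(tert-butyldimethylsilyl)oxy]-7,9-dihydroxy-3,7-dimethylundeca-2,10-dien-4-yn-6-one
Product: 11 (2S)-5-{(2Z)-4-[(tert-butyldimethylsilyl)oxy]but-2-en-2-yl}-2-[(2S)-2-hydroxybut-3-en-1-yl]-2-methylfuran-3(2H)-one
Conditions: Ph3PAuNTf2 (5 mol%), toluene, rt
Reagents that add atoms: none
Why: Gold-catalysed 5-endo-dig oxa-Michael cycloisomerisation adds the tertiary C10 hydroxyl to the activated ynone β-carbon C3 to give the 3(2H)-furanone (first ring), the C8 hydroxyl having no comparably favourable ring size, so both stereocentres and the Z alkene are kept.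

Step 7
Reactants: 11 (2S)-5-{(2Z)-4-[(tert-butyldimethylsilyl)oxy]but-2-en-2-yl}-2-[(2S)-2-hydroxybut-3-en-1-yl]-2-methylfuran-3(2H)-one; 12 2-(bromomethyl)prop-2-enoic acid
Product: 13 (2S)-1-[(2S)-5-{(2Z)-4-[(tert-butyldimethylsilyl)oxy]but-2-en-2-yl}-2-methyl-3-oxo-2,3-dihydrofuran-2-yl]but-3-en-2-yl 2-(bromomethyl)prop-2-enoate
Conditions: 12 (1.5 equiv), DCC (1.5 equiv), DMAP (5 mol%), CH2Cl2, 0 °C
Reagents that add atoms: none
Why: Steglich esterification of the only free hydroxyl (C8, retention) installs the acrylate that carries C11, C12 and C13, with DMAP kept catalytic and cold to avoid SN2′ attack on the allylic bromide.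

Step 8
Reactants: 13 (2S)-1-[(2S)-5-{(2Z)-4-[(tert-butyldimethylsilyl)oxy]but-2-en-2-yl}-2-methyl-3-oxo-2,3-dihydrofuran-2-yl]but-3-en-2-yl 2-(bromomethyl)prop-2-enoate
Product: 14 (2S)-2-{[(2S)-4-(bromomethyl)-5-oxo-2,5-dihydrofuran-2-yl]methyl}-5-{(2Z)-4-[(tert-butyldimethylsilyl)oxy]but-2-en-2-yl}-2-methylfuran-3(2H)-one
Conditions: second-generation Hoveyda–Grubbs catalyst (10 mol%), toluene (5 mM), 80 °C, argon sparge
Reagents that add atoms: none
Why: Ring-closing metathesis between the vinyl group and the 1,1-disubstituted acrylate alkene (ethene lost) closes the butenolide (second ring) in the manner of methacrylate-to-butenolide closures, allylic bromides being tolerated by ruthenium alkylidenes and the trisubstituted furanone-conjugated alkene being inert, so C8 is not touched.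

Step 9
Reactants: 14 (2S)-2-{[(2S)-4-(bromomethyl)-5-oxo-2,5-dihydrofuran-2-yl]methyl}-5-{(2Z)-4-[(tert-butyldimethylsilyl)oxy]but-2-en-2-yl}-2-methylfuran-3(2H)-one
Product: 15 (2S)-2-{[(2S)-4-(bromomethyl)-5-oxo-2,5-dihydrofuran-2-yl]methyl}-5-[(2Z)-4-hydroxybut-2-en-2-yl]-2-methylfuran-3(2H)-one
Conditions: HF (48% aq.), MeCN, 0 °C, 30 min; NaHCO3 quench
Reagents that add atoms: none
Why: Acidic fluoride desilylation of the primary allylic silyl ether is run amine-free, cold and briefly so that the allylic bromide, the base-sensitive butenolide C8–H and the Z-allylic alcohol are left alone.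

Step 10
Reactants: 15 (2S)-2-{[(2S)-4-(bromomethyl)-5-oxo-2,5-dihydrofuran-2-yl]methyl}-5-[(2Z)-4-hydroxybut-2-en-2-yl]-2-methylfuran-3(2H)-one
Product: 16 (2Z)-3-[(5S)-5-{[(2S)-4-(bromomethyl)-5-oxo-2,5-dihydrofuran-2-yl]methyl}-5-methyl-4-oxo-4,5-dihydrofuran-2-yl]but-2-enal
Conditions: MnO2 (20 equiv), CH2Cl2, rt, dark; used at once
Reagents that add atoms: none
Why: Heterogeneous MnO2 allylic oxidation is neutral and selective for the dienylic primary alcohol, giving the Z-enal without double-bond isomerisation and without touching the bromide.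

Step 11
Reactants: 16 (2Z)-3-[(5S)-5-{[(2S)-4-(bromomethyl)-5-oxo-2,5-dihydrofuran-2-yl]methyl}-5-methyl-4-oxo-4,5-dihydrofuran-2-yl]but-2-enal
Product: 18 (6R,7S,8S,10S)-6-hydroxy-1-oxo-3,10-epoxygermacra-2,4(Z),11(13)-trien-12,8-olide, via allylchromium 17 (not isolated)
Conditions: CrCl2 (8 equiv), THF, 16 added by syringe pump over 10 h (final 2 mM), rt; aq. NH4Cl
Reagents that add atoms: none
Why: Intramolecular Nozaki–Hiyama–Kishi (Barbier-type) allylation in which CrCl2 inserts into the allylic C–Br bond and the ring-locked allylchromium (C8 trans to CH2Cr) adds through its γ-carbon C7 to the aldehyde in a closed chair, on the butenolide face opposite the C9 tether (7,8-trans lactone, sets C7) and with the dienyl group equatorial (anti adduct, sets C6 as R), forming the C6–C7 bond, the exocyclic methylene and the ten-membered carbocycle (third ring) at high dilution.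

Step 12
Reactants: 18 (6R,7S,8S,10S)-6-hydroxy-1-oxo-3,10-epoxygermacra-2,4(Z),11(13)-trien-12,8-olide; 19 tiglic acid [(2E)-2-methylbut-2-enoic acid]
Product: 20 (6S,7R,8S,10S)-1-oxo-6-(tigloyloxy)-3,10-epoxygermacra-2,4(Z),11(13)-trien-12,8-olide (CNP0293168.2)
Conditions: PPh3 (3 equiv) and DIAD (3 equiv) premixed in toluene at 0 °C; then 19 (3 equiv); then 18; 0 °C to rt
Reagents that add atoms: none
Why: Mitsunobu esterification displaces the alkoxyphosphonium of the allylic 6R alcohol by tiglate with SN2 inversion to the 6S ester of the target, the betaine being pre-formed so that no free PPh3 meets the α-methylene lactone and the neutral conditions leaving C7, C8, C10 and the E tiglate geometry untouched.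

**Compound list**

1 | (S)-citramalic acid [(2S)-2-hydroxy-2-methylbutanedioic acid] | C[C@](O)(CC(=O)O)C(=O)O | starting material
2 | 2-[(4S)-2,2,4-trimethyl-5-oxo-1,3-dioxolan-4-yl]acetic acid | C[C@@]1(CC(=O)O)OC(C)(C)OC1=O | intermediate
3 | 2-[(4S)-2,2,4-trimethyl-5-oxo-1,3-dioxolan-4-yl]acetyl chloride | C[C@@]1(CC(=O)Cl)OC(C)(C)OC1=O | intermediate
4 | 2-[(4S)-2,2,4-trimethyl-5-oxo-1,3-dioxolan-4-yl]acetaldehyde | C[C@@]1(CC=O)OC(C)(C)OC1=O | intermediate
5 | (5S)-5-[(2S)-2-hydroxybut-3-en-1-yl]-2,2,5-trimethyl-1,3-dioxolan-4-one | C=C[C@@H](O)C[C@]1(C)OC(C)(C)OC1=O | intermediate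
6 | (3S,5S)-5-ethenyl-3-hydroxy-3-methyloxolan-2-one | C[C@]1(O)C[C@@H](C=C)OC1=O | intermediate
7 | (2Z)-3-methylpent-2-en-4-yn-1-ol | C#C/C(C)=C\CO | starting material
8 | tert-butyldimethyl{[(2Z)-3-methylpent-2-en-4-yn-1-yl]oxy}silane | C#C/C(C)=C\CO[Si](C)(C)C(C)(C)C | intermediate
9 | {(3Z)-5-[(tert-butyldimethylsilyl)oxy]-3-methylpent-3-en-1-yn-1-yl}lithium | [Li]C#C/C(C)=C\CO[Si](C)(C)C(C)(C)C | intermediate
10 | (2Z,7S,9S)-1-[(tert-butyldimethylsilyl)oxy]-7,9-dihydroxy-3,7-dimethylundeca-2,10-dien-4-yn-6-one | C=C[C@@H](O)C[C@](C)(O)C(=O)C#C/C(C)=C\CO[Si](C)(C)C(C)(C)C | intermediate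
11 | (2S)-5-{(2Z)-4-[(tert-butyldimethylsilyl)oxy]but-2-en-2-yl}-2-[(2S)-2-hydroxybut-3-en-1-yl]-2-methylfuran-3(2H)-one | O=C1C=C(/C(C)=C\CO[Si](C)(C)C(C)(C)C)O[C@@]1(C)C[C@H](O)C=C | intermediate
12 | 2-(bromomethyl)prop-2-enoic acid | C=C(CBr)C(=O)O | starting material
13 | (2S)-1-[(2S)-5-{(2Z)-4-[(tert-butyldimethylsilyl)oxy]but-2-en-2-yl}-2-methyl-3-oxo-2,3-dihydrofuran-2-yl]but-3-en-2-yl 2-(bromomethyl)prop-2-enoate | O=C1C=C(/C(C)=C\CO[Si](C)(C)C(C)(C)C)O[C@@]1(C)C[C@H](OC(=O)C(=C)CBr)C=C | intermediate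
14 | (2S)-2-{[(2S)-4-(bromomethyl)-5-oxo-2,5-dihydrofuran-2-yl]methyl}-5-{(2Z)-4-[(tert-butyldimethylsilyl)oxy]but-2-en-2-yl}-2-methylfuran-3(2H)-one | O=C1C=C(/C(C)=C\CO[Si](C)(C)C(C)(C)C)O[C@@]1(C)C[C@@H]2OC(=O)C(CBr)=C2 | intermediate
15 | (2S)-2-{[(2S)-4-(bromomethyl)-5-oxo-2,5-dihydrofuran-2-yl]methyl}-5-[(2Z)-4-hydroxybut-2-en-2-yl]-2-methylfuran-3(2H)-one | O=C1C=C(/C(C)=C\CO)O[C@@]1(C)C[C@@H]2OC(=O)C(CBr)=C2 | intermediate
16 | (2Z)-3-[(5S)-5-{[(2S)-4-(bromomethyl)-5-oxo-2,5-dihydrofuran-2-yl]methyl}-5-methyl-4-oxo-4,5-dihydrofuran-2-yl]but-2-enal | O=C1C=C(/C(C)=C\C=O)O[C@@]1(C)C[C@@H]2OC(=O)C(CBr)=C2 | intermediate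
17 | allylchromium dichloride of 16 (CrCl2 unit on the former CH2Br carbon) | O=C1C=C(/C(C)=C\C=O)O[C@@]1(C)C[C@@H]2OC(=O)C(C[Cr](Cl)Cl)=C2 | intermediate
18 | (6R,7S,8S,10S)-6-hydroxy-1-oxo-3,10-epoxygermacra-2,4(Z),11(13)-trien-12,8-olide | C=C1C(=O)O[C@H]2C[C@]3(C)OC(=CC3=O)/C(C)=C\[C@@H](O)[C@H]12 | intermediate
19 | tiglic acid [(2E)-2-methylbut-2-enoic acid] | C/C=C(\C)C(=O)O | starting material
20 | (6S,7R,8S,10S)-1-oxo-6-(tigloyloxy)-3,10-epoxygermacra-2,4(Z),11(13)-trien-12,8-olide (CNP0293168.2) | C=C1C(=O)O[C@H]2C[C@]3(C)OC(=CC3=O)/C(C)=C\[C@H](OC(=O)/C(C)=C/C)[C@H]12 | target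

**Step count and risks**

Total step count: 12 (11 on the main line plus the silylation of 7).
Longest linear sequence: 11 steps (1 → 2 → 4 → 6 → 10 → 11 → 13 → 14 → 15 → 16 → 18 → 20).

The three steps most likely to fail:

Step 11 (ring closure). The risks are oligomerisation, a cis-fused or C6-epimeric product, reduction of the dienal by divalent chromium, and acyl migration of the lactone to the new C6 hydroxyl. The fallback sets out from 14 and comes back at 18, replacing the reductive organochromium closure by a redox-neutral intramolecular allylboration that is triggered by the last oxidation. Compound 14 is treated with B2pin2, CuCl (10 mol%) and KOAc in DMF to give the allylboronate silyl ether F1. Desilylation (aq. HF, MeCN, 0 °C) gives the allylboronate alcohol F2, and MnO2 oxidation gives the allylboronate aldehyde F3. At 2 mM in toluene with Sc(OTf)3 (10 mol%), F3 closes through the same chair arrangement to the macrocyclic borate F4, and aqueous NaHCO3 work-up hydrolyses F4 to 18.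

Step 12 (Mitsunobu inversion). The carbinol is secondary, allylic and flanked by the C7 methine inside a bridged medium ring, so elimination or no reaction is possible. The fallback sets out from 18 and comes back at 20, inverting C6 by oxidation and reagent-controlled reduction and then acylating with retention. Dess–Martin periodinane (NaHCO3, CH2Cl2, 0 °C) gives the C6 ketone F5, which is used at once because its C7–H is now doubly activated. Reduction with (S)-Me-CBS oxazaborolidine and catecholborane at −78 °C (alkenyl side as the large group) gives the 6S alcohol F6. Tigloyl chloride, pyridine and catalytic DMAP in CH2Cl2 then give 20.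

Step 3 (asymmetric vinylation). The aldehyde is α-unbranched and enolisable, face selectivity may be only moderate, and divinylzinc is awkward to handle. The fallback sets out from 2 and comes back at 6, setting C8 by ketone reduction instead of aldehyde vinylation. The acid chloride 3 (made from 2 as in step 2) is coupled with ethynyltrimethylsilane (PdCl2(PPh3)2, CuI, Et3N, THF, rt) to give the silyl ynone F7. Asymmetric transfer hydrogenation with RuCl[(S,S)-TsDPEN](p-cymene) in i-PrOH gives the propargylic alcohol F8 with C8 as S. K2CO3 in MeOH followed by catalytic p-TsOH removes the silyl group and closes the lactone to the ethynyl lactone F9. Semi-hydrogenation (H2, Pd/CaCO3 poisoned with Pb(OAc)2, quinoline, EtOAc) returns to 6.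

**Further compounds**

F1 | step 11 | (2S)-5-{(2Z)-4-[(tert-butyldimethylsilyl)oxy]but-2-en-2-yl}-2-methyl-2-({(2S)-5-oxo-4-[(4,4,5,5-tetramethyl-1,3,2-dioxaborolan-2-yl)methyl]-2,5-dihydrofuran-2-yl}methyl)furan-3(2H)-one | O=C1C=C(/C(C)=C\CO[Si](C)(C)C(C)(C)C)O[C@@]1(C)C[C@@H]2OC(=O)C(CB3OC(C)(C)C(C)(C)O3)=C2
F2 | step 11 | (2S)-5-[(2Z)-4-hydroxybut-2-en-2-yl]-2-methyl-2-({(2S)-5-oxo-4-[(4,4,5,5-tetramethyl-1,3,2-dioxaborolan-2-yl)methyl]-2,5-dihydrofuran-2-yl}methyl)furan-3(2H)-one | O=C1C=C(/C(C)=C\CO)O[C@@]1(C)C[C@@H]2OC(=O)C(CB3OC(C)(C)C(C)(C)O3)=C2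
F3 | step 11 | (2Z)-3-[(5S)-5-methyl-4-oxo-5-({(2S)-5-oxo-4-[(4,4,5,5-tetramethyl-1,3,2-dioxaborolan-2-yl)methyl]-2,5-dihydrofuran-2-yl}methyl)-4,5-dihydrofuran-2-yl]but-2-enal | O=C1C=C(/C(C)=C\C=O)O[C@@]1(C)C[C@@H]2OC(=O)C(CB3OC(C)(C)C(C)(C)O3)=C2
F4 | step 11 | O-(4,4,5,5-tetramethyl-1,3,2-dioxaborolan-2-yl) derivative of 18 | C=C1C(=O)O[C@H]2C[C@]3(C)OC(=CC3=O)/C(C)=C\[C@@H](OB4OC(C)(C)C(C)(C)O4)[C@H]12
F5 | step 12 | (7R,8S,10S)-1,6-dioxo-3,10-epoxygermacra-2,4(Z),11(13)-trien-12,8-olide | C=C1C(=O)O[C@H]2C[C@]3(C)OC(=CC3=O)/C(C)=C\C(=O)[C@H]12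
F6 | step 12 | (6S,7S,8S,10S)-6-hydroxy-1-oxo-3,10-epoxygermacra-2,4(Z),11(13)-trien-12,8-olide | C=C1C(=O)O[C@H]2C[C@]3(C)OC(=CC3=O)/C(C)=C\[C@H](O)[C@H]12
F7 | step 3 | (5S)-2,2,5-trimethyl-5-[2-oxo-4-(trimethylsilyl)but-3-yn-1-yl]-1,3-dioxolan-4-one | C[C@@]1(CC(=O)C#C[Si](C)(C)C)OC(C)(C)OC1=O
F8 | step 3 | (5S)-5-[(2S)-2-hydroxy-4-(trimethylsilyl)but-3-yn-1-yl]-2,2,5-trimethyl-1,3-dioxolan-4-one | C[C@@]1(C[C@H](O)C#C[Si](C)(C)C)OC(C)(C)OC1=O
F9 | step 3 | (3S,5S)-5-ethynyl-3-hydroxy-3-methyloxolan-2-one | C#C[C@@H]1C[C@](C)(O)C(=O)O1
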